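The target is the ring-opened (seco-chromanol) hydroquinone of a tocotrienol-type acid (acid numbering: C14 carbinol carbon, C16 benzylic carbon). Two features are exploited: C15H2 adjoins the hydroxylated quaternary C14 (an epoxide-opening retron), and on the benzene ring the C3 methyl and the side-chain-bearing C1 both flank the C2 oxygen, so both descend from the two equivalent methyls of symmetric 2,6-dimethylhydroquinone dimethyl ether. In one operation, lateral potassiation of that arene and SN2 opening of an (R)-2-methyl-2-alkyloxirane (one step from farnesylacetone) form the C16–C15 bond, complete the carbon skeleton and release the tertiary (R)-carbinol unprotected. Terminal allylic oxidation and CAN/dithionite unmasking finish the synthesis.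

Key step: step 3

Remark: (5E,9E)-farnesylacetone is assumed to be purchasable isomerically pure (it is otherwise one acetoacetic ester alkylation away from (2E,6E)-farnesyl bromide).

Step 1
Reactants: 1 (5E,9E)-6,10,14-trimethylpentadeca-5,9,13-trien-2-one ((E,E)-farnesylacetone)
Product: 2 (R)-2-methyl-2-[(3E,7E)-4,8,12-trimethyltrideca-3,7,11-trien-1-yl]oxirane
Conditions: Me3S(O)I, NaH, THF (ylide preformed); (R)-LaLi3-tris(binaphthoxide) (5 mol %), (2,4,6-(MeO)3C6H2)3P=O (5 mol %), MS 5 Å, THF, rt
Reagents that add atoms: dimethylsulfoxonium methylide C[S+](C)(=O)[CH2-], generated from trimethylsulfoxonium iodide C[S+](C)(C)=O.[I-]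
Why: Catalytic asymmetric Corey–Chaykovsky epoxidation, in which the La/Li/binaphthoxide–phosphine oxide complex binds both the methyl ketone and the ylide and should deliver CH2 to the Si face of the carbonyl (O > CH2R > CH3), so the new stereocentre is set as R by catalyst control (the antipodal catalyst is taken if a test run shows the opposite sense), while the isolated trisubstituted alkenes are inert to the ylide.

Step 2
Reactants: 3 2,6-dimethylbenzene-1,4-diol (2,6-dimethylhydroquinone)
Product: 4 2,5-dimethoxy-1,3-dimethylbenzene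
Conditions: MeI, K2CO3, DMF, rt, Ar
Reagents that add atoms: iodomethane CI
Why: Williamson O-methylation of both phenoxides under argon should give the symmetric dimethyl ether, whose ether groups withstand the superbase of step 3 and can be removed oxidatively at the end.

Step 3
Reactants: 4 2,5-dimethoxy-1,3-dimethylbenzene (1.5 equiv); 2 (R)-2-methyl-2-[(3E,7E)-4,8,12-trimethyltrideca-3,7,11-trien-1-yl]oxirane
Product: 6 (3R,6E,10E)-1-(2,5-dimethoxy-3-methylphenyl)-3,7,11,15-tetramethylhexadeca-6,10,14-trien-3-ol, via benzylic potassium reagent 5 (not isolated)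
Conditions: 4, n-BuLi, KOt-Bu, 2,2,6,6-tetramethylpiperidine, THF, −78 °C; then 2, −78 → −20 °C; aq NH4Cl
Reagents that add atoms: none
Why: Under n-BuLi/KOt-Bu/TMP(H) (LiNK) conditions the amine shuttles the metal from kinetically formed aryl sites to the thermodynamically preferred benzylic position, giving benzylic potassium reagent 5, whose delocalised carbanion opens oxirane 2 by SN2 attack at the unsubstituted ring CH2, forging the ArCH2–CH2 bond and releasing the tertiary alkoxide. The closest known reaction type is lateral (benzylic) metalation of methoxytoluenes followed by alkylation with an epoxide. No ring is closed. No new stereocentre is created: the quaternary oxirane carbon is not attacked, its C–O bond stays intact and its configuration passes unchanged into C3 of 6 (still R, because the CIP order O > former oxirane CH2 > chain CH2 > CH3 is retained). The step needs benzylic rather than ring metalation (secured by the TMP(H)-mediated equilibration; the two methyl groups of 4 are equivalent by the mirror plane through C2 and C5, so only one benzylic anion exists), attack at CH2 rather than at the quaternary carbon (secured by sterics) and mono-alkylation (secured by the excess of 4). The triene chain of 2 offers neither an acidic nor an electrophilic site to the reagent.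

Step 4
Reactants: 6 (3R,6E,10E)-1-(2,5-dimethoxy-3-methylphenyl)-3,7,11,15-tetramethylhexadeca-6,10,14-trien-3-ol
Product: 7 (2E,6E,10E,14R)-16-(2,5-dimethoxy-3-methylphenyl)-2,6,10,14-tetramethylhexadeca-2,6,10-triene-1,14-diol
Conditions: SeO2 (cat.), t-BuOOH, salicylic acid (cat.), CH2Cl2, 0 °C → rt
Reagents that add atoms: tert-butyl hydroperoxide CC(C)(C)OO
Why: Catalytic SeO2/t-BuOOH allylic oxidation (ene reaction, then [2,3]-sigmatropic shift) should select the (E)-methyl group of the terminal isopropylidene unit, the most accessible trisubstituted alkene, and give the (E)-allylic alcohol as is usual for polyprenyl chains; conversion is kept partial, 6 is recycled and any enal formed is carried into step 5.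

Step 5
Reactants: 7 (2E,6E,10E,14R)-16-(2,5-dimethoxy-3-methylphenyl)-2,6,10,14-tetramethylhexadeca-2,6,10-triene-1,14-diol
Product: 9 (2E,6E,10E,14R)-16-(2,5-dimethoxy-3-methylphenyl)-14-hydroxy-2,6,10,14-tetramethylhexadeca-2,6,10-trienoic acid, via enal 8 (not isolated)
Conditions: MnO2, CH2Cl2, rt; filter, concentrate; then NaClO2, NaH2PO4, 2-methyl-2-butene, t-BuOH/H2O, rt
Reagents that add atoms: sodium chlorite [Na+].[O-]Cl=O
Why: MnO2 should oxidise only the primary allylic alcohol to the (E)-enal, and the Pinnick oxidation (NaClO2 with 2-methyl-2-butene as HOCl scavenger) takes the enal to the acid without touching the tertiary alcohol, the alkenes or the electron-rich arene.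

Step 6
Reactants: 9 (2E,6E,10E,14R)-16-(2,5-dimethoxy-3-methylphenyl)-14-hydroxy-2,6,10,14-tetramethylhexadeca-2,6,10-trienoic acid
Product: 11 (2E,6E,10E,14R)-16-(2,5-dihydroxy-3-methylphenyl)-14-hydroxy-2,6,10,14-tetramethylhexadeca-2,6,10-trienoic acid, via quinone acid 10 (not isolated)
Conditions: (NH4)2Ce(NO3)6, MeCN/H2O, 0 °C; extract into EtOAc; then aq Na2S2O4, EtOAc/H2O, rt, Ar
Reagents that add atoms: water O
Why: CAN oxidative demethylation of the p-dimethoxyarene should give the p-benzoquinone, which sodium dithionite reduces to the hydroquinone; the cold, brief oxidation and an acid-free work-up under argon should leave the tertiary alcohol (no cyclodehydration to a chromanol), the alkenes, the acid and the stereocentre unchanged.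

Compound list
1 | (5E,9E)-6,10,14-trimethylpentadeca-5,9,13-trien-2-one ((E,E)-farnesylacetone) | CC(C)=CCC/C(C)=C/CC/C(C)=C/CCC(C)=O | starting material
2 | (R)-2-methyl-2-[(3E,7E)-4,8,12-trimethyltrideca-3,7,11-trien-1-yl]oxirane | CC(C)=CCC/C(C)=C/CC/C(C)=C/CC[C@@]1(C)OC1 | intermediate
3 | 2,6-dimethylbenzene-1,4-diol (2,6-dimethylhydroquinone) | Cc1cc(O)cc(C)c1O | starting material
4 | 2,5-dimethoxy-1,3-dimethylbenzene | COc1cc(C)c(OC)c(C)c1 | intermediate
5 | (2,5-dimethoxy-3-methylbenzyl)potassium | [K]Cc1cc(OC)cc(C)c1OC | intermediate (not isolated)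
6 | (3R,6E,10E)-1-(2,5-dimethoxy-3-methylphenyl)-3,7,11,15-tetramethylhexadeca-6,10,14-trien-3-ol | CC(C)=CCC/C(C)=C/CC/C(C)=C/CC[C@@](C)(O)CCc1cc(OC)cc(C)c1OC | intermediate
7 | (2E,6E,10E,14R)-16-(2,5-dimethoxy-3-methylphenyl)-2,6,10,14-tetramethylhexadeca-2,6,10-triene-1,14-diol | C/C(=C\CC/C(C)=C/CC[C@@](C)(O)CCc1cc(OC)cc(C)c1OC)CC/C=C(\C)CO | intermediate
8 | (2E,6E,10E,14R)-16-(2,5-dimethoxy-3-methylphenyl)-14-hydroxy-2,6,10,14-tetramethylhexadeca-2,6,10-trienal | C/C(=C\CC/C(C)=C/CC[C@@](C)(O)CCc1cc(OC)cc(C)c1OC)CC/C=C(\C)C=O | intermediate (not isolated)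
9 | (2E,6E,10E,14R)-16-(2,5-dimethoxy-3-methylphenyl)-14-hydroxy-2,6,10,14-tetramethylhexadeca-2,6,10-trienoic acid | C/C(=C\CC/C(C)=C/CC[C@@](C)(O)CCc1cc(OC)cc(C)c1OC)CC/C=C(\C)C(=O)O | intermediate
10 | (2E,6E,10E,14R)-14-hydroxy-2,6,10,14-tetramethyl-16-(5-methyl-3,6-dioxocyclohexa-1,4-dien-1-yl)hexadeca-2,6,10-trienoic acid | C/C(=C\CC/C(C)=C/CC[C@@](C)(O)CCC1=CC(=O)C=C(C)C1=O)CC/C=C(\C)C(=O)O | intermediate (not isolated)
11 | (2E,6E,10E,14R)-16-(2,5-dihydroxy-3-methylphenyl)-14-hydroxy-2,6,10,14-tetramethylhexadeca-2,6,10-trienoic acid | C/C(=C\CC/C(C)=C/CC[C@@](C)(O)CCc1cc(O)cc(C)c1O)CC/C=C(\C)C(=O)O | target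

Total step count: 6. Longest linear sequence: 5 steps (steps 1, 3, 4, 5, 6 from 1).

Steps most likely to fail

Step 3 (key step). Metalation may occur at a ring position ortho to the C5 methoxy group instead of at the methyl group, or the strongly basic medium may isomerise the oxirane to an allylic alkoxide instead of substituting it. The fallback makes the same bond with a sulfone-stabilised, much less basic benzylic carbanion. It sets out from 4 and returns to the route at 6. Radical bromination of 4 (NBS in slight deficit, AIBN, PhCF3, reflux) should give 1-(bromomethyl)-2,5-dimethoxy-3-methylbenzene F1. Displacement with sodium benzenesulfinate (DMF, rt) should give 1-[(benzenesulfonyl)methyl]-2,5-dimethoxy-3-methylbenzene F2. Lithiation (n-BuLi, THF/DMPU, −78 °C) and opening of oxirane 2 at its CH2 terminus (→ rt) should give (3R,6E,10E)-1-(benzenesulfonyl)-1-(2,5-dimethoxy-3-methylphenyl)-3,7,11,15-tetramethylhexadeca-6,10,14-trien-3-ol F3 as a mixture of C1 epimers. Reductive desulfonylation (Mg, MeOH, rt) then gives 6.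

Step 4. Oxidation may also occur at internal allylic methylene groups or run on past the alcohol, so that site selectivity is poor on a late, valuable intermediate. The fallback moves the oxidation to the cheap starting ketone. It sets out from 1 and returns at 7. SeO2 (cat.)/t-BuOOH on 1 should give (5E,9E,13E)-15-hydroxy-6,10,14-trimethylpentadeca-5,9,13-trien-2-one F4. Silylation (TBSCl, imidazole, DMF) gives (5E,9E,13E)-15-[(tert-butyldimethylsilyl)oxy]-6,10,14-trimethylpentadeca-5,9,13-trien-2-one F5. The conditions of step 1 convert it into tert-butyl(dimethyl){[(2E,6E,10E)-2,6,10-trimethyl-13-[(2R)-2-methyloxiran-2-yl]trideca-2,6,10-trien-1-yl]oxy}silane F6. Opening with benzylic potassium reagent 5 under the conditions of step 3 gives (3R,6E,10E,14E)-16-[(tert-butyldimethylsilyl)oxy]-1-(2,5-dimethoxy-3-methylphenyl)-3,7,11,15-tetramethylhexadeca-6,10,14-trien-3-ol F7. Desilylation (Bu4NF, THF) gives 7.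

Step 1. Enantiofacial discrimination between the methyl and the CH2CH2R arm of an aliphatic methyl ketone may be weak, and no later step could correct it. The fallback takes the stereocentre from the chiral pool. It bypasses 1, sets out from commercial (2E,6E)-farnesyl bromide and (S)-2-methylglycidol (C[C@]1(CO)CO1), and returns at 2. Farnesyl bromide and sodium benzenesulfinate (DMF, rt) give [(2E,6E)-3,7,11-trimethyldodeca-2,6,10-trien-1-yl]sulfonylbenzene F8. Its lithio derivative (n-BuLi, THF/DMPU, −78 °C → rt) opens the oxirane CH2 of (S)-2-methylglycidol, used as its lithium alkoxide, to give (2R,5E,9E)-4-(benzenesulfonyl)-2,6,10,14-tetramethylpentadeca-5,9,13-triene-1,2-diol F9 (C4 epimers). Palladium-catalysed hydride desulfonylation (LiBHEt3, PdCl2(dppp) cat., THF, 0 °C) should give (2R,5E,9E)-2,6,10,14-tetramethylpentadeca-5,9,13-triene-1,2-diol F10 with the alkene position and geometry retained. Selective primary tosylation (TsCl, Et3N, DMAP cat., CH2Cl2, 0 °C) gives (2R,5E,9E)-2-hydroxy-2,6,10,14-tetramethylpentadeca-5,9,13-trien-1-yl 4-methylbenzenesulfonate F11. Ring closure (K2CO3, MeOH, rt) gives 2; the quaternary carbon is never a reaction site, so its configuration is carried through.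

Further compounds
F1 | step 3 | 1-(bromomethyl)-2,5-dimethoxy-3-methylbenzene | BrCc1cc(OC)cc(C)c1OC
F2 | step 3 | 1-[(benzenesulfonyl)methyl]-2,5-dimethoxy-3-methylbenzene | COc1cc(C)c(OC)c(CS(=O)(=O)c2ccccc2)c1
F3 | step 3 | (3R,6E,10E)-1-(benzenesulfonyl)-1-(2,5-dimethoxy-3-methylphenyl)-3,7,11,15-tetramethylhexadeca-6,10,14-trien-3-ol (C1 epimers) | CC(C)=CCC/C(C)=C/CC/C(C)=C/CC[C@@](C)(O)CC(c1cc(OC)cc(C)c1OC)S(=O)(=O)c1ccccc1
F4 | step 4 | (5E,9E,13E)-15-hydroxy-6,10,14-trimethylpentadeca-5,9,13-trien-2-one | OC/C(C)=C/CC/C(C)=C/CC/C(C)=C/CCC(C)=O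
F5 | step 4 | (5E,9E,13E)-15-[(tert-butyldimethylsilyl)oxy]-6,10,14-trimethylpentadeca-5,9,13-trien-2-one | CC(C)(C)[Si](C)(C)OC/C(C)=C/CC/C(C)=C/CC/C(C)=C/CCC(C)=O
F6 | step 4 | tert-butyl(dimethyl){[(2E,6E,10E)-2,6,10-trimethyl-13-[(2R)-2-methyloxiran-2-yl]trideca-2,6,10-trien-1-yl]oxy}silane | CC(C)(C)[Si](C)(C)OC/C(C)=C/CC/C(C)=C/CC/C(C)=C/CC[C@@]1(C)OC1
F7 | step 4 | (3R,6E,10E,14E)-16-[(tert-butyldimethylsilyl)oxy]-1-(2,5-dimethoxy-3-methylphenyl)-3,7,11,15-tetramethylhexadeca-6,10,14-trien-3-ol | CC(C)(C)[Si](C)(C)OC/C(C)=C/CC/C(C)=C/CC/C(C)=C/CC[C@@](C)(O)CCc1cc(OC)cc(C)c1OC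
F8 | step 1 | [(2E,6E)-3,7,11-trimethyldodeca-2,6,10-trien-1-yl]sulfonylbenzene | CC(C)=CCC/C(C)=C/CC/C(C)=C/CS(=O)(=O)c1ccccc1
F9 | step 1 | (2R,5E,9E)-4-(benzenesulfonyl)-2,6,10,14-tetramethylpentadeca-5,9,13-triene-1,2-diol (C4 epimers) | CC(C)=CCC/C(C)=C/CC/C(C)=C/C(C[C@@](C)(O)CO)S(=O)(=O)c1ccccc1
F10 | step 1 | (2R,5E,9E)-2,6,10,14-tetramethylpentadeca-5,9,13-triene-1,2-diol | CC(C)=CCC/C(C)=C/CC/C(C)=C/CC[C@@](C)(O)CO
F11 | step 1 | (2R,5E,9E)-2-hydroxy-2,6,10,14-tetramethylpentadeca-5,9,13-trien-1-yl 4-methylbenzenesulfonate | CC(C)=CCC/C(C)=C/CC/C(C)=C/CC[C@@](C)(O)COS(=O)(=O)c1ccc(C)cc1
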